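**Plan**

- Retrosynthesis: after removal of three silyl groups, ring C is opened at C2–C3 (carbenoid C–H insertion). The O1–CH2 ether bond is then cut (Mitsunobu) to a ring A 2-hydroxyacetophenone and a ring B benzyl alcohol. The diazo carbon goes back to the acetyl CH3, the ring A C6–prenyl bond to an O-prenyl ether (Claisen–Cope), and the two ring B prenyl bonds to ortho C-alkylation of 4-bromophenol.
- Enabling feature: C2 carries one hydrogen and is bonded to O1 and to ring B. With C2–C3 cut it is an O1-bound benzylic CH2, activated twice over, six atoms from a carbene at C3 (C3–C4–C4a–C8a–O1–C2).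
- Forward: the ring A piece (steps 1–3) and the ring B piece (steps 4–6) are made separately and joined at O1 (step 7). The acetyl group becomes the diazoketone (step 8), ring C, the only ring formed, closes in step 9, and step 10 frees the phenols.
- Regiochemistry of ring A: the Claisen–Cope sequence puts the prenyl group para to the hydroxyl that becomes O1, which fixes the 6-prenyl rather than the 8-prenyl pattern.
- Stereochemistry: C2 (R), the only stereocentre, is set in step 9 by the chiral carboxylate ligands of the dirhodium catalyst, which select one of the two enantiotopic benzylic hydrogens. The non-basic deprotection preserves it.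

Key step: step 9

Assumption: the target is read as the (2R)-flavanone, and Rh2(S-PTTL)4 is taken to be the catalyst antipode that gives (2R); if the induction runs the other way, Rh2(R-PTTL)4 (from D-tert-leucine) is used with no other change.

TBS = tert-butyldimethylsilyl; prenyl = 3-methylbut-2-enyl.

**Route**

Step 1
Reactants: 1 1-(2,4,6-trihydroxyphenyl)ethanone (dried); 2 tert-butyldimethylsilyl chloride
Product: 3 1-[2,4-bis(tert-butyldimethylsilyloxy)-6-hydroxyphenyl]ethanone
Conditions: 2 (2.1 equiv), imidazole, DMF, 0 °C → rt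
Reagents that add atoms: tert-butyldimethylsilyl chloride 2, CC(C)(C)[Si](C)(C)Cl
Why: Phenol silylation; the para hydroxyl and one of the two equivalent ortho hydroxyls react, while the last hydroxyl is held in a hydrogen bond to the acetyl carbonyl and should stay free.

Step 2
Reactants: 3 1-[2,4-bis(TBSO)-6-hydroxyphenyl]ethanone; 4 3-methylbut-2-en-1-ol (prenol)
Product: 5 1-[2,4-bis(tert-butyldimethylsilyloxy)-6-(3-methylbut-2-enyloxy)phenyl]ethanone
Conditions: 4, PPh3, DIAD, THF, 0 °C → rt
Reagents that add atoms: 3-methylbut-2-en-1-ol 4, CC(C)=CCO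
Why: Mitsunobu etherification of an acidic, hydrogen-bonded phenol with a primary allylic alcohol; the neutral conditions leave the aryl silyl ethers in place, where a carbonate alkylation could shift or cleave them.

Step 3
Reactants: 5 1-[2,4-bis(TBSO)-6-(prenyloxy)phenyl]ethanone
Product: 8 1-[2,4-bis(tert-butyldimethylsilyloxy)-6-hydroxy-3-(3-methylbut-2-enyl)phenyl]ethanone, via ortho-dienone 6 (not isolated), via para-dienone 7 (not isolated)
Conditions: PhNEt2, 200 °C, argon, sealed tube
Reagents that add atoms: none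
Why: Aromatic Claisen rearrangement to the only free ortho carbon gives 6 with a 1,1-dimethylallyl group, a Cope shift carries the allyl unit on to the para carbon as a linear prenyl group (7), and tautomerisation gives 8; the para carbon lies between the two silyloxy groups, so the prenyl group ends para to the free hydroxyl, as C6 is para to C8a–O1 in the target.

Step 4
Reactants: 9 4-bromophenol; 10 1-bromo-3-methylbut-2-ene (prenyl bromide)
Product: 11 4-bromo-2,6-bis(3-methylbut-2-enyl)phenol
Conditions: NaH (2.2 equiv), 10 (2.2 equiv), toluene, 0 °C → rt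
Reagents that add atoms: 1-bromo-3-methylbut-2-ene 10, CC(C)=CCBr
Why: ortho-Selective C-alkylation of a sodium phenoxide held as a tight ion pair in a non-polar solvent; the para position is blocked by bromine, so both prenyl groups should enter next to oxygen.

Step 5
Reactants: 11 4-bromo-2,6-bis(prenyl)phenol; 2 tert-butyldimethylsilyl chloride
Product: 12 [4-bromo-2,6-bis(3-methylbut-2-enyl)phenoxy](tert-butyl)dimethylsilane
Conditions: 2, imidazole, DMF, 40 °C
Reagents that add atoms: tert-butyldimethylsilyl chloride 2, CC(C)(C)[Si](C)(C)Cl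
Why: Silylation of a 2,6-dialkylphenol whose flanking carbons are primary CH2 groups, so the oxygen remains accessible to the silyl chloride–imidazole reagent.

Step 6
Reactants: 12 TBS ether of 4-bromo-2,6-bis(prenyl)phenol; 13 paraformaldehyde
Product: 15 [4-(tert-butyldimethylsilyloxy)-3,5-bis(3-methylbut-2-enyl)phenyl]methanol, via aryllithium 14 (not isolated)
Conditions: n-BuLi, THF, −78 °C; then (CH2O)n, −78 °C → rt; aq NH4Cl
Reagents that add atoms: formaldehyde from paraformaldehyde 13, C=O
Why: Bromine–lithium exchange at −78 °C outruns deprotonation of the allylic benzylic CH2 groups, and the aryllithium adds to formaldehyde (hydroxymethylation) to give the benzylic alcohol whose carbon becomes C2.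

Step 7
Reactants: 8 1-[2,4-bis(TBSO)-6-hydroxy-3-prenylphenyl]ethanone; 15 [4-(TBSO)-3,5-bis(prenyl)phenyl]methanol
Product: 16 1-[2,4-bis(tert-butyldimethylsilyloxy)-6-{[4-(tert-butyldimethylsilyloxy)-3,5-bis(3-methylbut-2-enyl)phenyl]methoxy}-3-(3-methylbut-2-enyl)phenyl]ethanone
Conditions: PPh3, DIAD, toluene, 0 °C → rt
Reagents that add atoms: benzyl alcohol 15, CC(C)=CCc1cc(CO)cc(CC=C(C)C)c1O[Si](C)(C)C(C)(C)C
Why: Mitsunobu etherification joins the ring A phenol oxygen (future O1) to the primary benzylic carbon (future C2) without base and without an ionisable para-silyloxybenzyl halide.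

Step 8
Reactants: 16 ring A acetophenone benzyl ether; 17 2,2,2-trifluoroethyl trifluoroacetate; 18 4-acetamidobenzenesulfonyl azide
Product: 21-precursor numbering note does not apply; 20 2-diazo-1-[2,4-bis(tert-butyldimethylsilyloxy)-6-{[4-(tert-butyldimethylsilyloxy)-3,5-bis(3-methylbut-2-enyl)phenyl]methoxy}-3-(3-methylbut-2-enyl)phenyl]ethanone, via trifluoroacetyl diketone 19 (not isolated)
Conditions: LiN(SiMe3)2, THF, −78 °C; 17, −78 °C; aq NH4Cl; then 18, Et3N, H2O (1 equiv), MeCN, rt
Reagents that add atoms: 2,2,2-trifluoroethyl trifluoroacetate 17, O=C(OCC(F)(F)F)C(F)(F)F (its CF3CO group is carried by 19 only); 4-acetamidobenzenesulfonyl azide 18, CC(=O)Nc1ccc(cc1)S(=O)(=O)N=[N+]=[N-] (supplies N2)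
Why: Detrifluoroacetylative diazo transfer, a deacylative Regitz diazo transfer: the lithium enolate of the methyl ketone is trifluoroacetylated, and the activated diketone takes the diazo group from the sulfonyl azide with loss of the trifluoroacetyl group as the N-acyl sulfonamide; at −78 °C acylation should precede any shift of the ortho silyl group to the enolate oxygen.

Step 9
Reactants: 20 ring A diazomethyl ketone
Product: 22-precursor numbering note does not apply; 21 (2R)-5,7-bis(tert-butyldimethylsilyloxy)-2-[4-(tert-butyldimethylsilyloxy)-3,5-bis(3-methylbut-2-enyl)phenyl]-6-(3-methylbut-2-enyl)chroman-4-one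
Conditions: Rh2(S-PTTL)4 [dirhodium tetrakis(N-phthaloyl-(S)-tert-leucinate)] (2 mol %), CH2Cl2, 4 Å MS, 0 °C, slow addition of 20
Reagents that add atoms: none
Why: The dirhodium tetracarboxylate expels N2 from 20 to give a transient electrophilic rhodium-bound carbene at C3, which takes the hydrogen of the O1-bound benzylic CH2 with its bonding pair through a three-centre transition state and forms C2–C3 as the metal leaves; this is the known intramolecular carbenoid C–H insertion of 2-alkoxyaryl diazoketones to chroman-4-ones under chiral dirhodium carboxylates. Ring C closes as a six-membered ring by 1,6-insertion (C3, C4, C4a, C8a, O1, C2), and a five-membered insertion is excluded because the fifth atom is O1. C2 is the only new stereocentre and is set by the catalyst alone: the phthalimido walls of the tert-leucinate ligands distinguish the two enantiotopic benzylic hydrogens, as they do in insertions of 2-benzyloxyaryl diazoacetates. The step needs insertion to win over attack of the carbene on the O1 lone pair (five-membered oxonium ylide, then Stevens benzyl shift) and over cyclopropanation; the hydride-donor strength of a CH2 flanked by O1 and the para-silyloxy ring B, a carboxylate-ligated rhodium rather than a copper catalyst, high dilution, and the fact that no prenyl double bond can reach C3 through an unstrained ring should secure this. The silyl ethers on O5 and O7 offer no activated C–H and shield the O5 lone pairs.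

Step 10
Reactants: 21 (2R)-tris(TBS) flavanone
Product: 22 (2R)-5,7-dihydroxy-2-[4-hydroxy-3,5-bis(3-methylbut-2-enyl)phenyl]-6-(3-methylbut-2-enyl)chroman-4-one
Conditions: Bu4NF (3.5 equiv), AcOH (4 equiv), THF, 0 °C → rt
Reagents that add atoms: none
Why: Fluoride cleaves the three aryl silyl ethers while the acetic acid buffer keeps the freed phenols protonated, so neither enolate-driven retro-oxa-Michael opening of ring C nor quinone-methide opening from a ring B phenoxide can racemise C2, and the prenyl groups are inert at this acidity.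

(In steps 8 and 9 the Product lines name compounds 20 and 21 respectively; the short "numbering note" phrases carry no chemical meaning.)

**Compound list**

1 | 1-(2,4,6-trihydroxyphenyl)ethanone | CC(=O)c1c(O)cc(O)cc1O | starting material
2 | tert-butyldimethylsilyl chloride | CC(C)(C)[Si](C)(C)Cl | starting material
3 | 1-[2,4-bis(TBSO)-6-hydroxyphenyl]ethanone | CC(=O)c1c(O)cc(O[Si](C)(C)C(C)(C)C)cc1O[Si](C)(C)C(C)(C)C | intermediate
4 | 3-methylbut-2-en-1-ol | CC(C)=CCO | starting material
5 | 1-[2,4-bis(TBSO)-6-(3-methylbut-2-enyloxy)phenyl]ethanone | CC(=O)c1c(OCC=C(C)C)cc(O[Si](C)(C)C(C)(C)C)cc1O[Si](C)(C)C(C)(C)C | intermediate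
6 | 2-acetyl-3,5-bis(TBSO)-6-(2-methylbut-3-en-2-yl)cyclohexa-2,4-dien-1-one (racemic, not isolated) | CC(=O)C1=C(O[Si](C)(C)C(C)(C)C)C=C(O[Si](C)(C)C(C)(C)C)C(C(C)(C)C=C)C1=O | intermediate
7 | 2-acetyl-3,5-bis(TBSO)-4-(3-methylbut-2-enyl)cyclohexa-2,5-dien-1-one (not isolated) | CC(=O)C1=C(O[Si](C)(C)C(C)(C)C)C(CC=C(C)C)C(O[Si](C)(C)C(C)(C)C)=CC1=O | intermediate
8 | 1-[2,4-bis(TBSO)-6-hydroxy-3-(3-methylbut-2-enyl)phenyl]ethanone | CC(=O)c1c(O)cc(O[Si](C)(C)C(C)(C)C)c(CC=C(C)C)c1O[Si](C)(C)C(C)(C)C | intermediate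
9 | 4-bromophenol | Oc1ccc(Br)cc1 | starting material
10 | 1-bromo-3-methylbut-2-ene | CC(C)=CCBr | starting material
11 | 4-bromo-2,6-bis(3-methylbut-2-enyl)phenol | CC(C)=CCc1cc(Br)cc(CC=C(C)C)c1O | intermediate
12 | [4-bromo-2,6-bis(3-methylbut-2-enyl)phenoxy](tert-butyl)dimethylsilane | CC(C)=CCc1cc(Br)cc(CC=C(C)C)c1O[Si](C)(C)C(C)(C)C | intermediate
13 | paraformaldehyde (formaldehyde source) | C=O | starting material
14 | [4-(TBSO)-3,5-bis(3-methylbut-2-enyl)phenyl]lithium (not isolated) | [Li]c1cc(CC=C(C)C)c(O[Si](C)(C)C(C)(C)C)c(CC=C(C)C)c1 | intermediate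
15 | [4-(TBSO)-3,5-bis(3-methylbut-2-enyl)phenyl]methanol | CC(C)=CCc1cc(CO)cc(CC=C(C)C)c1O[Si](C)(C)C(C)(C)C | intermediate
16 | 1-[2,4-bis(TBSO)-6-{[4-(TBSO)-3,5-bis(3-methylbut-2-enyl)phenyl]methoxy}-3-(3-methylbut-2-enyl)phenyl]ethanone | CC(=O)c1c(OCc2cc(CC=C(C)C)c(O[Si](C)(C)C(C)(C)C)c(CC=C(C)C)c2)cc(O[Si](C)(C)C(C)(C)C)c(CC=C(C)C)c1O[Si](C)(C)C(C)(C)C | intermediate
17 | 2,2,2-trifluoroethyl trifluoroacetate | O=C(OCC(F)(F)F)C(F)(F)F | starting material
18 | 4-acetamidobenzenesulfonyl azide | CC(=O)Nc1ccc(cc1)S(=O)(=O)N=[N+]=[N-] | starting material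
19 | 4,4,4-trifluoro-1-[aryl of 16]butane-1,3-dione (not isolated) | O=C(CC(=O)C(F)(F)F)c1c(OCc2cc(CC=C(C)C)c(O[Si](C)(C)C(C)(C)C)c(CC=C(C)C)c2)cc(O[Si](C)(C)C(C)(C)C)c(CC=C(C)C)c1O[Si](C)(C)C(C)(C)C | intermediate
20 | 2-diazo-1-[2,4-bis(TBSO)-6-{[4-(TBSO)-3,5-bis(3-methylbut-2-enyl)phenyl]methoxy}-3-(3-methylbut-2-enyl)phenyl]ethanone | [N-]=[N+]=CC(=O)c1c(OCc2cc(CC=C(C)C)c(O[Si](C)(C)C(C)(C)C)c(CC=C(C)C)c2)cc(O[Si](C)(C)C(C)(C)C)c(CC=C(C)C)c1O[Si](C)(C)C(C)(C)C | intermediate
21 | (2R)-5,7-bis(TBSO)-2-[4-(TBSO)-3,5-bis(3-methylbut-2-enyl)phenyl]-6-(3-methylbut-2-enyl)chroman-4-one | CC(C)=CCc1cc([C@H]2CC(=O)c3c(cc(O[Si](C)(C)C(C)(C)C)c(CC=C(C)C)c3O[Si](C)(C)C(C)(C)C)O2)cc(CC=C(C)C)c1O[Si](C)(C)C(C)(C)C | intermediate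
22 | (2R)-5,7-dihydroxy-2-[4-hydroxy-3,5-bis(3-methylbut-2-enyl)phenyl]-6-(3-methylbut-2-enyl)chroman-4-one | CC(C)=CCc1cc([C@H]2CC(=O)c3c(cc(O)c(CC=C(C)C)c3O)O2)cc(CC=C(C)C)c1O | target

**Count**

Total steps: 10. Longest linear sequence: 7 steps (1, 2, 3, 7, 8, 9, 10 from compound 1); the ring B branch (steps 4–6) joins at step 7.

**Steps most likely to fail**

Step 9. The carbene may be captured by the O1 lone pair to give a five-membered oxonium ylide that rearranges by a Stevens benzyl shift, or the two enantiotopic benzylic hydrogens may be poorly distinguished. The fallback sets out from 8 and 12 and returns at 21, forming the C2–ring B bond instead of C2–C3. Phenol 8 is condensed with Me2NCH(OMe)2 in warm toluene to the (E)-enaminone F1, which is closed with pyridinium p-toluenesulfonate, with loss of dimethylamine, to 5,7-bis(TBSO)-6-prenylchromone F2. Bromide 12 is converted by n-BuLi and B(OiPr)3, then aqueous NH4Cl, into the arylboronic acid F3. Asymmetric conjugate addition of F3 to F2 with Pd(OCOCF3)2 and the enantiomer of the tert-butyl pyridine-oxazoline ligand that delivers (2R) (NH4PF6, H2O, ClCH2CH2Cl, 60 °C) should then give 21.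

Step 8. The ortho silyl group may migrate from the aryl oxygen to the enolate oxygen, or the hindered enolate may be acylated incompletely. The fallback sets out from 16 and returns at 20 without any strong base. Ketone 16 is heated with Me2NCH(OMe)2 to the (E)-enaminone F4. Azide 18 in MeCN at rt then adds across the enamine double bond, and the triazoline fragments to diazoketone 20 and an N-sulfonyl formamidine (diazo transfer to an enaminone).

Step 3. At 200 °C the aryl silyl ethers may be lost or scrambled, the prenyl ether may shed isoprene, or the rearrangement may stop at the ortho stage. The fallback sets out from 1 (with 10, 2 and 15) and returns at 16, bypassing steps 1–3 and 7. Ketone 1 is C-prenylated with 10 and DBU in THF to 2,4,6-trihydroxy-3-prenylacetophenone F5. The non-hydrogen-bonded para hydroxyl is silylated with one equivalent of 2 to the 4-silyl ether F6. Mitsunobu etherification with 15 should favour the hydrogen-bonded hydroxyl flanked by H over the one flanked by the prenyl group, giving the mono-phenol F7 after chromatographic removal of the regioisomer. Silylation of the remaining hydroxyl with tert-butyldimethylsilyl triflate and 2,6-lutidine gives 16.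

**Further compounds**

F1 | step 9 | (E)-1-[2,4-bis(TBSO)-6-hydroxy-3-(3-methylbut-2-enyl)phenyl]-3-(dimethylamino)prop-2-en-1-one | CN(C)/C=C/C(=O)c1c(O)cc(O[Si](C)(C)C(C)(C)C)c(CC=C(C)C)c1O[Si](C)(C)C(C)(C)C
F2 | step 9 | 5,7-bis(TBSO)-6-(3-methylbut-2-enyl)-4H-chromen-4-one | O=c1ccoc2cc(O[Si](C)(C)C(C)(C)C)c(CC=C(C)C)c(O[Si](C)(C)C(C)(C)C)c12
F3 | step 9 | [4-(TBSO)-3,5-bis(3-methylbut-2-enyl)phenyl]boronic acid | CC(C)=CCc1cc(B(O)O)cc(CC=C(C)C)c1O[Si](C)(C)C(C)(C)C
F4 | step 8 | (E)-3-(dimethylamino)-1-[2,4-bis(TBSO)-6-{[4-(TBSO)-3,5-bis(3-methylbut-2-enyl)phenyl]methoxy}-3-(3-methylbut-2-enyl)phenyl]prop-2-en-1-one | CN(C)/C=C/C(=O)c1c(OCc2cc(CC=C(C)C)c(O[Si](C)(C)C(C)(C)C)c(CC=C(C)C)c2)cc(O[Si](C)(C)C(C)(C)C)c(CC=C(C)C)c1O[Si](C)(C)C(C)(C)C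
F5 | step 3 | 1-[2,4,6-trihydroxy-3-(3-methylbut-2-enyl)phenyl]ethanone | CC(=O)c1c(O)cc(O)c(CC=C(C)C)c1O
F6 | step 3 | 1-[4-(TBSO)-2,6-dihydroxy-3-(3-methylbut-2-enyl)phenyl]ethanone | CC(=O)c1c(O)cc(O[Si](C)(C)C(C)(C)C)c(CC=C(C)C)c1O
F7 | step 3 | 1-[4-(TBSO)-2-hydroxy-6-{[4-(TBSO)-3,5-bis(3-methylbut-2-enyl)phenyl]methoxy}-3-(3-methylbut-2-enyl)phenyl]ethanone | CC(=O)c1c(OCc2cc(CC=C(C)C)c(O[Si](C)(C)C(C)(C)C)c(CC=C(C)C)c2)cc(O[Si](C)(C)C(C)(C)C)c(CC=C(C)C)c1O
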